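**Strategy**

The C30 skeleton is cut at the C2'–C3' bond of the side chain, where the two-carbon tether from ring carbon C3 of the cyclohexenol meets the first trisubstituted alkene (C3'=C4'). This gives a C11 ring piece carrying a vinyl group and a C19 farnesyl-derived (E)-2-iodo-2-alkene. The key step is a one-pot hydroboration/B-alkyl Suzuki–Miyaura coupling: 9-BBN turns the vinyl group of the unprotected vinylcyclohexenol into a primary alkylborane, which palladium joins to the alkenyl iodide with retention of the E geometry, giving camelliol C directly. The ring, with both stereocentres, comes from a biomimetic cyclization of (S)-6,7-epoxygeranyl acetate.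

Key step: step 8

Remark: the L-fructose-derived enantiomer of the Shi ketone is treated as an accessible catalyst (it adds no atoms), and the cyclopentadienyl rings of zirconium compounds are drawn η1 in SMILES.

**Route**

Step 1
Reactants: 1 (2E,6E)-farnesyl bromide; 2 propyne
Product: 5 (6E,10E)-7,11,15-trimethylhexadeca-6,10,14-trien-2-yne, via 1,3-dilithiopropyne 3 (not isolated), via lithium acetylide 4 (not isolated)
Conditions: 2 (1.6 equiv), n-BuLi (3.2 equiv), TMEDA, Et2O/hexane, −78 → 0 °C; then 1, THF, −78 °C → rt; then MeI (excess), DMPU, 0 °C → rt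
Reagents that add atoms: n-butyllithium, [Li]CCCC (its lithium stays only in intermediates 3 and 4); methyl iodide, CI
Why: The propargylic carbanion of the dianion is its more nucleophilic site and should displace the primary allylic bromide by SN2 without touching the alkene geometry, after which the remaining lithium acetylide 4 is C-methylated by MeI (dianion propargylation followed by acetylide alkylation).

Step 2
Reactants: 5 (6E,10E)-7,11,15-trimethylhexadeca-6,10,14-trien-2-yne
Product: 7 (2E,6E,10E)-2-iodo-7,11,15-trimethylhexadeca-2,6,10,14-tetraene, via alkenylzirconocene chloride 6 (not isolated)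
Conditions: Cp2ZrHCl (1.8 equiv), THF, rt → 45 °C; then I2, THF, 0 °C
Reagents that add atoms: Cp2ZrHCl (Schwartz reagent), [H][Zr](Cl)(C1C=CC=C1)C1C=CC=C1 (its zirconium stays only in intermediate 6); iodine, II
Why: syn-Hydrozirconation with excess Schwartz reagent under equilibrating conditions should place zirconium on the less hindered, methyl-bearing alkyne carbon while the trisubstituted alkenes react far more slowly, and iodinolysis of the C–Zr bond with retention gives the (E)-2-iodo-2-alkene (hydrozirconation–iodination).

Step 3
Reactants: 8 geranyl acetate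
Product: 9 (2E)-5-[(2S)-3,3-dimethyloxiran-2-yl]-3-methylpent-2-en-1-yl acetate [(S)-6,7-epoxygeranyl acetate]
Conditions: ent-Shi ketone (0.3 equiv), Oxone (2KHSO5·KHSO4·K2SO4), K2CO3, Bu4NHSO4 (cat.), Na2B4O7/Na2EDTA buffer, MeCN–CH2(OMe)2–H2O, 0 °C
Reagents that add atoms: potassium peroxymonosulfate (active salt of Oxone), [K+].[O-]S(=O)(=O)OO
Why: Shi asymmetric epoxidation, in which the chiral dioxirane attacks the electron-rich 6,7-alkene (the 2,3-alkene is deactivated by the allylic acetate) through the spiro transition state that, for this catalyst enantiomer, should set the (S) configuration at the oxirane CH.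

Step 4
Reactants: 9 (S)-6,7-epoxygeranyl acetate
Product: 10 [(1R,5S)-5-hydroxy-2,6,6-trimethylcyclohex-2-en-1-yl]methyl acetate
Conditions: ZrCl4 (1.5 equiv), CH2Cl2, −78 → −20 °C; then H2O
Reagents that add atoms: none
Why: Lewis-acid-triggered cationic epoxy-olefin cyclization, in which the 2,3-alkene opens the activated oxirane at its tertiary carbon anti to the C–O bond through a chair transition state (6-endo closure), the E alkene placing CH2OAc equatorial and therefore cis to the retained (S)-hydroxyl, and loss of a ring CH2 proton from the tertiary cation gives the endocyclic alkene.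

Step 5
Reactants: 10 [(1R,5S)-5-hydroxy-2,6,6-trimethylcyclohex-2-en-1-yl]methyl acetate
Product: 11 (1S,3R)-3-(hydroxymethyl)-2,2,4-trimethylcyclohex-4-en-1-ol
Conditions: K2CO3 (0.2 equiv), MeOH, rt
Reagents that add atoms: none
Why: Base-catalysed transesterification with methanol should remove the primary acetate without touching the stereocentres or the ring alkene.

Step 6
Reactants: 11 (1S,3R)-3-(hydroxymethyl)-2,2,4-trimethylcyclohex-4-en-1-ol
Product: 12 (1R,5S)-5-hydroxy-2,6,6-trimethylcyclohex-2-ene-1-carbaldehyde
Conditions: TEMPO (0.1 equiv), PhI(OAc)2 (1.1 equiv), CH2Cl2, 0 °C → rt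
Reagents that add atoms: none
Why: TEMPO/PhI(OAc)2 oxidation, in which the hindered oxoammonium salt should take the primary alcohol much faster than the neopentylic secondary one and the mild medium should spare the epimerisable β,γ-unsaturated aldehyde, whose closed lactol form F3 reacts through the open aldehyde in step 7.

Step 7
Reactants: 12 (1R,5S)-5-hydroxy-2,6,6-trimethylcyclohex-2-ene-1-carbaldehyde
Product: 13 (1S,3R)-3-ethenyl-2,2,4-trimethylcyclohex-4-en-1-ol
Conditions: Ph3PCH3Br (3.0 equiv), KOt-Bu (2.9 equiv), THF, 0 °C; then 12, −78 °C → rt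
Reagents that add atoms: methyltriphenylphosphonium bromide, C[P+](c1ccccc1)(c1ccccc1)c1ccccc1.[Br-]
Why: Wittig methylenation with excess ylide (one equivalent serves to deprotonate the hydroxyl) should convert the aldehyde to the vinyl group at low temperature faster than α-epimerisation or conjugation can occur.

Step 8
Reactants: 13 (1S,3R)-3-ethenyl-2,2,4-trimethylcyclohex-4-en-1-ol; 7 (2E,6E,10E)-2-iodo-7,11,15-trimethylhexadeca-2,6,10,14-tetraene
Product: 15 camelliol C, via B-alkyl-9-BBN borane 14 (not isolated)
Conditions: 9-BBN (2.2 equiv), THF, 0 °C → rt; then 3 M aq. Cs2CO3; then 7, PdCl2(dppf) (10 mol %), AsPh3 (10 mol %), DMF, rt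
Reagents that add atoms: 9-borabicyclo[3.3.1]nonane (9-BBN), B1C2CCCC1CCC2 (its boron and ring stay only in intermediate 14)
Why: 9-BBN adds anti-Markovnikov and chemoselectively to the monosubstituted vinyl group of 13 (the trisubstituted ring alkene is too hindered for this borane, and polyene 7 is added only after the borane is quenched) to give primary alkylborane 14; aqueous Cs2CO3 then forms the hydroxyborate, zerovalent palladium inserts into the C–I bond of 7 with retention, the primary alkyl group transmetalates, and reductive elimination forms the C2'(sp3)–C3'(sp2) bond. The closest known reaction type is the B-alkyl Suzuki–Miyaura coupling of a 2-iodo-2-alkene with a B-alkyl-9-BBN. No ring is closed and no stereocentre is created; the E geometry of the new trisubstituted alkene is carried over unchanged from 7, and ring carbons C1 and C3 are not touched. The selectivities needed are hydroboration of one alkene out of two in 13 and coupling faster than β-hydride elimination, which the bulk of 9-BBN and the wide-bite-angle dppf ligand (with AsPh3 to speed transmetalation) should secure. The free hydroxyl needs no protection, since any O–B bond formed with the excess 9-BBN is hydrolysed by the aqueous base.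

**Compound list**

1 | (2E,6E)-farnesyl bromide, (2E,6E)-1-bromo-3,7,11-trimethyldodeca-2,6,10-triene | CC(C)=CCC/C(C)=C/CC/C(C)=C/CBr | starting material
2 | propyne | CC#C | starting material
3 | 1,3-dilithiopropyne | [Li]CC#C[Li] | intermediate
4 | [(5E,9E)-6,10,14-trimethylpentadeca-5,9,13-trien-1-yn-1-yl]lithium (lithium acetylide) | CC(C)=CCC/C(C)=C/CC/C(C)=C/CCC#C[Li] | intermediate
5 | (6E,10E)-7,11,15-trimethylhexadeca-6,10,14-trien-2-yne | CC(C)=CCC/C(C)=C/CC/C(C)=C/CCC#CC | intermediate
6 | chlorobis(cyclopentadienyl)[(2E,6E,10E)-7,11,15-trimethylhexadeca-2,6,10,14-tetraen-2-yl]zirconium | CC(C)=CCC/C(C)=C/CC/C(C)=C/CC/C=C(\C)[Zr](Cl)(C1C=CC=C1)C1C=CC=C1 | intermediate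
7 | (2E,6E,10E)-2-iodo-7,11,15-trimethylhexadeca-2,6,10,14-tetraene | CC(C)=CCC/C(C)=C/CC/C(C)=C/CC/C=C(\C)I | intermediate
8 | geranyl acetate, (2E)-3,7-dimethylocta-2,6-dien-1-yl acetate | CC(C)=CCC/C(C)=C/COC(C)=O | starting material
9 | (2E)-5-[(2S)-3,3-dimethyloxiran-2-yl]-3-methylpent-2-en-1-yl acetate | CC1(C)O[C@H]1CC/C(C)=C/COC(C)=O | intermediate
10 | [(1R,5S)-5-hydroxy-2,6,6-trimethylcyclohex-2-en-1-yl]methyl acetate (OH and CH2OAc cis) | CC(=O)OC[C@@H]1C(C)=CC[C@H](O)C1(C)C | intermediate
11 | (1S,3R)-3-(hydroxymethyl)-2,2,4-trimethylcyclohex-4-en-1-ol | OC[C@@H]1C(C)=CC[C@H](O)C1(C)C | intermediate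
12 | (1R,5S)-5-hydroxy-2,6,6-trimethylcyclohex-2-ene-1-carbaldehyde | O=C[C@@H]1C(C)=CC[C@H](O)C1(C)C | intermediate
13 | (1S,3R)-3-ethenyl-2,2,4-trimethylcyclohex-4-en-1-ol | C=C[C@@H]1C(C)=CC[C@H](O)C1(C)C | intermediate
14 | (1S,3R)-3-[2-(9-borabicyclo[3.3.1]nonan-9-yl)ethyl]-2,2,4-trimethylcyclohex-4-en-1-ol | C1CCC2CCCC1B2CC[C@@H]1C(C)=CC[C@H](O)C1(C)C | intermediate
15 | camelliol C, (1S,3R)-2,2,4-trimethyl-3-[(3E,7E,11E)-3,8,12,16-tetramethylheptadeca-3,7,11,15-tetraen-1-yl]cyclohex-4-en-1-ol | CC(C)=CCC/C(C)=C/CC/C(C)=C/CC/C=C(\C)CC[C@@H]1C(C)=CC[C@H](O)C1(C)C | target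

**Count**

Total step count: 8. Longest linear sequence: 6 steps (steps 3 to 8, from geranyl acetate 8).

**Steps most likely to fail**

Step 4. The tertiary cation may lose the wrong proton (exocyclic instead of endocyclic alkene), be trapped by the hydroxyl as a bridged ether, or the epoxide may rearrange to a ketone by hydride shift before it cyclizes. The fallback sets out from 9 and replaces the cationic closure by a radical one. Cp2TiCl (trivalent titanium, generated from Cp2TiCl2 and manganese powder, THF, rt) opens the epoxide homolytically, the tertiary radical closes the same chair-like six-membered ring, and the alkyltitanium formed should eliminate only to the exocyclic alkene, [(1R,3S)-3-hydroxy-2,2-dimethyl-6-methylidenecyclohexyl]methyl acetate F1. RhCl3·3H2O (cat., EtOH, 70 °C) then moves the alkene into the ring toward the less hindered CH2, and the fallback comes back to the route at 10.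

Step 6. The lactol form may be oxidised further to the lactone, and the free β,γ-unsaturated aldehyde may epimerise or move its alkene into conjugation during handling. The fallback sets out from 11 and drives the oxidation on purpose (TEMPO cat., PhI(OAc)2 2.5 equiv, CH2Cl2) to the bridged lactone (1R,5S)-2,8,8-trimethyl-6-oxabicyclo[3.2.1]oct-2-en-7-one F2, which locks the cis relationship and cannot epimerise. DIBAL-H (CH2Cl2, −78 °C) reduces it to the lactol (1R,5S)-2,8,8-trimethyl-6-oxabicyclo[3.2.1]oct-2-en-7-ol F3, and the Wittig conditions of step 7 applied to F3 bring the fallback back to the route at 13.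

Step 1. The dianion may also react in the allenyl or SN2' sense, and the one-pot methylation of the acetylide may stay incomplete. The fallback sets out from 1 and uses a silyl-blocked monoanion instead. Alkylation with 3-lithio-1-(trimethylsilyl)propyne (from 1-(trimethylsilyl)propyne and n-BuLi, THF, −78 °C), whose silyl group enforces attack through the propargylic carbon, should give trimethyl[(5E,9E)-6,10,14-trimethylpentadeca-5,9,13-trien-1-yn-1-yl]silane F4. K2CO3/MeOH removes silicon to give (5E,9E)-6,10,14-trimethylpentadeca-5,9,13-trien-1-yne F5, and n-BuLi (THF, −78 °C) converts this to lithium acetylide 4, where the fallback comes back to the route (MeI then gives 5).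

Further compounds
F1 | step 4 | [(1R,3S)-3-hydroxy-2,2-dimethyl-6-methylidenecyclohexyl]methyl acetate | CC(=O)OC[C@@H]1C(=C)CC[C@H](O)C1(C)C
F2 | step 6 | (1R,5S)-2,8,8-trimethyl-6-oxabicyclo[3.2.1]oct-2-en-7-one | O=C2[C@@H]1C(C)=CC[C@H](O2)C1(C)C
F3 | step 6 | (1R,5S)-2,8,8-trimethyl-6-oxabicyclo[3.2.1]oct-2-en-7-ol (lactol, either configuration at C7) | OC2[C@@H]1C(C)=CC[C@H](O2)C1(C)C
F4 | step 1 | trimethyl[(5E,9E)-6,10,14-trimethylpentadeca-5,9,13-trien-1-yn-1-yl]silane | CC(C)=CCC/C(C)=C/CC/C(C)=C/CCC#C[Si](C)(C)C
F5 | step 1 | (5E,9E)-6,10,14-trimethylpentadeca-5,9,13-trien-1-yne | CC(C)=CCC/C(C)=C/CC/C(C)=C/CCC#C
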